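**Assumption:** the SMILES is read as all‑E (3R,3′R,6′R)‑siphonaxanthin 19‑[(2E)‑dodec‑2‑enoate] (siphonein); positions are given in carotenoid numbering (C8 ketone, C9=C10 enone, C19 = CH2O carbon); (R)‑α‑ionone, (4R,6R)‑actinol, the C10 dialdehyde and (E)‑dodec‑2‑enoic acid are taken as commercial, and simple reagents are named under "Reagents that add atoms" without a number.

## Retrosynthetic overview

1. C19–O ester bond, made last: target ⇒ Morita–Baylis–Hillman (MBH) carbinol (C10–OH, C9=CH2, C8 ketone) + free (E)‑dodec‑2‑enoic acid, by a dehydrative SN2′ acyloxylation that also sets 9E.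
2. C9–C10: MBH carbinol ⇒ β‑ring vinyl ketone + ε‑C27 heptaenal (MBH reaction).
3. C27 heptaenal ⇒ ε‑C15 phosphonium salt + C10 dialdehyde (Wittig), then a C2 Wittig homologation; C6′ comes from (R)‑α‑ionone, C3′ from an enzymatic allylic C–H hydroxylation.
4. Vinyl ketone ⇒ actinol (C3 stereocentre) via Barton vinyl iodide, Negishi coupling (C6–C7) and Weinreb amide/vinyl Grignard.
5. No ring is formed: both cyclohexene rings are bought intact (ε‑ring from α‑ionone, β‑ring from actinol).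

All polyene steps (4, 5, 10, 11) are run in the dark under argon with a trace of BHT.

## Route

**Step 1**
Reactants: 1 (R)‑α‑ionone
Product: 2 (3E)‑4‑[(1R,4R)‑4‑hydroxy‑2,6,6‑trimethylcyclohex‑2‑en‑1‑yl]but‑3‑en‑2‑one [(3R,6R)‑3‑hydroxy‑α‑ionone]
Conditions: engineered P450 BM3 (CYP102A1) variant selective for C3 of α‑ionone (cell‑free extract), NADP+ (cat.), glucose dehydrogenase, D‑glucose, air, KPi pH 7.5, 2% EtOH, 25 °C
Reagents that add atoms: dioxygen, O=O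
Why: P450 allylic C–H hydroxylation (oxygen rebound) at the ring allylic CH2, with OH delivered to the face anti to the C6 side chain, which gives the trans (3R,6R) alcohol and leaves C6 untouched.

**Step 2**
Reactants: 2 (3R,6R)‑3‑hydroxy‑α‑ionone
Product: 3 (1R,4R)‑4‑[(1E)‑3‑hydroxy‑3‑methylpenta‑1,4‑dien‑1‑yl]‑3,5,5‑trimethylcyclohex‑2‑en‑1‑ol (both epimers at the tertiary carbinol)
Conditions: CH2=CHMgBr (3.0 equiv), THF, −20 → 0 °C; then cold pH 7 buffer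
Reagents that add atoms: vinylmagnesium bromide, C=C[Mg]Br
Why: Grignard 1,2‑addition to the enone carbonyl (vinyl‑ionol type); one equivalent is consumed by the free OH, and the uncontrolled new carbinol centre is erased in step 3.

**Step 3**
Reactants: 3 C15 vinyl carbinol
Product: 4 [(2E,4E)‑5‑[(1R,4R)‑4‑hydroxy‑2,6,6‑trimethylcyclohex‑2‑en‑1‑yl]‑3‑methylpenta‑2,4‑dien‑1‑yl]triphenylphosphonium bromide
Conditions: PPh3·HBr (1.05 equiv), MeOH, 0 °C → rt; crystallise the (2E,4E) salt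
Reagents that add atoms: triphenylphosphine hydrobromide, [Br-].[PH+](c1ccccc1)(c1ccccc1)c1ccccc1
Why: Allylic transposition (SN1/SN2′) of the tertiary bis‑allylic carbinol with PPh3 attacking the primary terminus (classical C15 Wittig‑salt formation); the ring secondary allylic OH ionises much more slowly.

**Step 4**
Reactants: 4 C15 phosphonium bromide; 5 (2E,4E,6E)‑2,7‑dimethylocta‑2,4,6‑trienedial
Product: 7 (2E,4E,6E,8E,10E,12E)‑13‑[(1R,4R)‑4‑hydroxy‑2,6,6‑trimethylcyclohex‑2‑en‑1‑yl]‑2,7,11‑trimethyltrideca‑2,4,6,8,10,12‑hexaenal, via C15 phosphonium ylide 6 (not isolated)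
Conditions: 5 (2.0 equiv), 1,2‑epoxybutane, EtOH, 75 °C; then I2 (1 mol%), CH2Cl2, rt; chromatography (5 recovered)
Reagents that add atoms: none
Why: Wittig olefination with the epoxide as neutral HBr scavenger; excess dialdehyde favours the mono‑adduct, and the E/Z mixture at the new C11′=C12′ bond is equilibrated to all‑E by iodine.

**Step 5**
Reactants: 7 C25 aldehyde
Product: 9 (2E,4E,6E,8E,10E,12E,14E)‑15‑[(1R,4R)‑4‑hydroxy‑2,6,6‑trimethylcyclohex‑2‑en‑1‑yl]‑4,9,13‑trimethylpentadeca‑2,4,6,8,10,12,14‑heptaenal, via C27 dioxolane acetal 8 (not isolated)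
Conditions: (1,3‑dioxolan‑2‑ylmethyl)PPh3Br (2.5 equiv), t‑BuOK (2.4 equiv), THF, 0 °C, then 7, 0 °C → rt; then 5% aq. oxalic acid, THF, rt; I2 (cat.)
Reagents that add atoms: (1,3‑dioxolan‑2‑ylmethyl)triphenylphosphonium bromide, [Br-].C1COC(O1)C[P+](c1ccccc1)(c1ccccc1)c1ccccc1; water, O
Why: Wittig two‑carbon homologation with a masked formyl ylide followed by acetal hydrolysis; the aldehyde is unmasked only after the ylide is gone, so there is no over‑homologation, and acid/iodine gives the (11E) enal.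

**Step 6**
Reactants: 10 (4R,6R)‑4‑hydroxy‑2,2,6‑trimethylcyclohexanone (actinol)
Product: 11 (1R,5R)‑4‑hydrazinylidene‑3,3,5‑trimethylcyclohexan‑1‑ol
Conditions: N2H4·H2O (10 equiv), Et3N, EtOH, reflux
Reagents that add atoms: hydrazine, NN
Why: Hydrazone condensation of the hindered ketone (first half of the Barton vinyl iodide synthesis); the carbinol stereocentre is not involved.

**Step 7**
Reactants: 11 actinol hydrazone
Product: 12 (1R)‑4‑iodo‑3,5,5‑trimethylcyclohex‑3‑en‑1‑ol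
Conditions: I2 (2.2 equiv), tetramethylguanidine (6 equiv), THF, 0 °C → rt; then 60 °C
Reagents that add atoms: iodine, II
Why: Barton vinyl iodide synthesis (oxidation to the diazoalkane, iodination, N2 loss, elimination); only C5–H can be lost, so the tetrasubstituted C5=C6 iodide forms and the free OH is tolerated.

**Step 8**
Reactants: 12 vinyl iodide
Product: 13 2‑[(4R)‑4‑hydroxy‑2,6,6‑trimethylcyclohex‑1‑en‑1‑yl]‑N‑methoxy‑N‑methylacetamide
Conditions: BrZnCH2C(O)N(OMe)Me (3 equiv, from the bromoacetamide, Zn dust, TMSCl cat., THF), Pd2(dba)3 (2.5 mol%), XPhos (6 mol%), THF, 60 °C, slow addition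
Reagents that add atoms: 2‑bromo‑N‑methoxy‑N‑methylacetamide, CON(C)C(=O)CBr
Why: Negishi cross‑coupling of a Reformatsky‑type zinc amide enolate with the vinyl iodide forms C6–C7; a bulky biarylphosphine handles the hindered iodide and the weakly basic zinc reagent tolerates the free OH.

**Step 9**
Reactants: 13 Weinreb amide
Product: 14 1‑[(4R)‑4‑hydroxy‑2,6,6‑trimethylcyclohex‑1‑en‑1‑yl]but‑3‑en‑2‑one
Conditions: CH2=CHMgBr (3.5 equiv), THF, −78 → −20 °C; inverse quench into cold dilute aq. acid; used at once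
Reagents that add atoms: vinylmagnesium bromide, C=C[Mg]Br
Why: Weinreb ketone synthesis, in which the chelated tetrahedral adduct prevents over‑addition; the acidic inverse quench keeps the released amine from adding to the vinyl ketone.

**Step 10**
Reactants: 9 C27 heptaenal; 14 vinyl ketone
Product: 15 (5E,7E,9E,11E,13E,15E,17E)‑4‑hydroxy‑1‑[(4R)‑4‑hydroxy‑2,6,6‑trimethylcyclohex‑1‑en‑1‑yl]‑18‑[(1R,4R)‑4‑hydroxy‑2,6,6‑trimethylcyclohex‑2‑en‑1‑yl]‑7,12,16‑trimethyl‑3‑methylideneoctadeca‑5,7,9,11,13,15,17‑heptaen‑2‑one (both C10 epimers)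
Conditions: 14 (2.5 equiv, in portions), DABCO (1.0 equiv), 1,4‑dioxane/H2O 4:1, 20 °C
Reagents that add atoms: none
Why: Morita–Baylis–Hillman reaction, in which DABCO adds to the only Michael acceptor (CH2= of 14), the ammonium enolate adds to the aldehyde and DABCO is expelled, forming C9–C10; the C10 epimer mixture is erased in step 11.

**Step 11**
Reactants: 15 MBH carbinol; 16 (2E)‑dodec‑2‑enoic acid
Product: 17 (3R,3′R,6′R,all‑E)‑3,3′‑dihydroxy‑8‑oxo‑7,8‑dihydro‑β,ε‑caroten‑19‑yl (2E)‑dodec‑2‑enoate (siphonein)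
Conditions: 16 (2.0 equiv), DABCO (20 mol%), 4 Å MS, PhMe, 45 °C
Reagents that add atoms: none
Why: Proposed new method: amine‑catalysed dehydrative SN2′/SN2 acyloxylation of an unactivated MBH alcohol by a free carboxylic acid — DABCO (or the carboxylate) adds to the C19 methylene, the resulting β‑hydroxy ketone loses water by acid‑assisted E1cB because this creates the fully conjugated polyenone, and the 2‑(ammoniomethyl)enone carboxylate ion pair collapses at C19 (any C10 ester re‑enters by the same addition–elimination), so all isomers funnel to the 19‑ester with the thermodynamic 9E geometry while the ring hydroxyls, which are not part of a Michael acceptor, stay untouched; the closest known reaction type is the DABCO‑mediated SN2′–SN2 substitution and 1,3‑acyloxy shift of MBH acetates and carbonates.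

## Compound list

1 | (R)‑α‑ionone, (3E)‑4‑[(1R)‑2,6,6‑trimethylcyclohex‑2‑en‑1‑yl]but‑3‑en‑2‑one | CC(=O)/C=C/[C@H]1C(C)=CCCC1(C)C | starting material
2 | (3R,6R)‑3‑hydroxy‑α‑ionone, (3E)‑4‑[(1R,4R)‑4‑hydroxy‑2,6,6‑trimethylcyclohex‑2‑en‑1‑yl]but‑3‑en‑2‑one | CC(=O)/C=C/[C@H]1C(C)=C[C@H](O)CC1(C)C | intermediate
3 | (1R,4R)‑4‑[(1E)‑3‑hydroxy‑3‑methylpenta‑1,4‑dien‑1‑yl]‑3,5,5‑trimethylcyclohex‑2‑en‑1‑ol (epimers at the tertiary carbinol) | C=CC(C)(O)/C=C/[C@H]1C(C)=C[C@H](O)CC1(C)C | intermediate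
4 | [(2E,4E)‑5‑[(1R,4R)‑4‑hydroxy‑2,6,6‑trimethylcyclohex‑2‑en‑1‑yl]‑3‑methylpenta‑2,4‑dien‑1‑yl]triphenylphosphonium bromide | [Br-].C(/C=C(C)/C=C/[C@H]1C(C)=C[C@H](O)CC1(C)C)[P+](c1ccccc1)(c1ccccc1)c1ccccc1 | intermediate
5 | (2E,4E,6E)‑2,7‑dimethylocta‑2,4,6‑trienedial (C10 dialdehyde) | O=C/C(C)=C/C=C/C=C(C)/C=O | starting material
6 | C15 phosphonium ylide of 4 | [CH-](/C=C(C)/C=C/[C@H]1C(C)=C[C@H](O)CC1(C)C)[P+](c1ccccc1)(c1ccccc1)c1ccccc1 | intermediate (not isolated)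
7 | (2E,4E,6E,8E,10E,12E)‑13‑[(1R,4R)‑4‑hydroxy‑2,6,6‑trimethylcyclohex‑2‑en‑1‑yl]‑2,7,11‑trimethyltrideca‑2,4,6,8,10,12‑hexaenal (C25 aldehyde) | O=C/C(C)=C/C=C/C=C(C)/C=C/C=C(C)/C=C/[C@H]1C(C)=C[C@H](O)CC1(C)C | intermediate
8 | 2‑[(3E,5E,7E,9E,11E,13E)‑14‑[(1R,4R)‑4‑hydroxy‑2,6,6‑trimethylcyclohex‑2‑en‑1‑yl]‑3,8,12‑trimethyltetradeca‑1,3,5,7,9,11,13‑heptaen‑1‑yl]‑1,3‑dioxolane (C27 dioxolane acetal, 1E/1Z mixture) | C1COC(O1)C=C/C(C)=C/C=C/C=C(C)/C=C/C=C(C)/C=C/[C@H]2C(C)=C[C@H](O)CC2(C)C | intermediate (not isolated)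
9 | (2E,4E,6E,8E,10E,12E,14E)‑15‑[(1R,4R)‑4‑hydroxy‑2,6,6‑trimethylcyclohex‑2‑en‑1‑yl]‑4,9,13‑trimethylpentadeca‑2,4,6,8,10,12,14‑heptaenal (C27 aldehyde) | O=C/C=C/C(C)=C/C=C/C=C(C)/C=C/C=C(C)/C=C/[C@H]1C(C)=C[C@H](O)CC1(C)C | intermediate
10 | (4R,6R)‑4‑hydroxy‑2,2,6‑trimethylcyclohexanone (actinol) | O=C1[C@H](C)C[C@@H](O)CC1(C)C | starting material
11 | (1R,5R)‑4‑hydrazinylidene‑3,3,5‑trimethylcyclohexan‑1‑ol | NN=C1[C@H](C)C[C@@H](O)CC1(C)C | intermediate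
12 | (1R)‑4‑iodo‑3,5,5‑trimethylcyclohex‑3‑en‑1‑ol | IC1=C(C)C[C@@H](O)CC1(C)C | intermediate
13 | 2‑[(4R)‑4‑hydroxy‑2,6,6‑trimethylcyclohex‑1‑en‑1‑yl]‑N‑methoxy‑N‑methylacetamide | CON(C)C(=O)CC1=C(C)C[C@@H](O)CC1(C)C | intermediate
14 | 1‑[(4R)‑4‑hydroxy‑2,6,6‑trimethylcyclohex‑1‑en‑1‑yl]but‑3‑en‑2‑one | C=CC(=O)CC1=C(C)C[C@@H](O)CC1(C)C | intermediate
15 | MBH carbinol, (5E,7E,9E,11E,13E,15E,17E)‑4‑hydroxy‑1‑[(4R)‑4‑hydroxy‑2,6,6‑trimethylcyclohex‑1‑en‑1‑yl]‑18‑[(1R,4R)‑4‑hydroxy‑2,6,6‑trimethylcyclohex‑2‑en‑1‑yl]‑7,12,16‑trimethyl‑3‑methylideneoctadeca‑5,7,9,11,13,15,17‑heptaen‑2‑one (C4 epimers) | C=C(C(O)/C=C/C(C)=C/C=C/C=C(C)/C=C/C=C(C)/C=C/[C@H]1C(C)=C[C@H](O)CC1(C)C)C(=O)CC1=C(C)C[C@@H](O)CC1(C)C | intermediate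
16 | (2E)‑dodec‑2‑enoic acid | CCCCCCCCC/C=C/C(=O)O | starting material
17 | siphonein, (3R,3′R,6′R,all‑E)‑3,3′‑dihydroxy‑8‑oxo‑7,8‑dihydro‑β,ε‑caroten‑19‑yl (2E)‑dodec‑2‑enoate | CCCCCCCCC/C=C/C(=O)OC\C(=C/C=C/C(C)=C/C=C/C=C(C)/C=C/C=C(C)/C=C/[C@H]1C(C)=C[C@H](O)CC1(C)C)C(=O)CC1=C(C)C[C@@H](O)CC1(C)C | target

## Step count and risks

Total steps: 11. Longest linear sequence: 7 (steps 1–5, 10, 11); the second branch is steps 6–9.

Three steps most likely to fail: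

**Step 11 (the proposed new step).** Risk: water is not lost from the DABCO adduct, or the heptaenyl carbinol ionises and gives retro/anhydro polyenes. The fallback uses known protecting‑group and Mitsunobu chemistry. It sets out from 9 and 14, which are each silylated (TBSCl, imidazole, DMF) to the TBS ether of the C27 aldehyde F1 and the TBS ether of the vinyl ketone F2. These are joined by the MBH reaction of step 10 to the bis‑TBS MBH carbinol F3, in which C10–OH is the only free hydroxyl. F3 undergoes the known Mitsunobu SN2′ esterification of MBH alcohols with 16 (PPh3, DIAD, THF, −20 °C) to give bis‑TBS siphonein F4; any unrearranged C10 ester is moved to C19 by the known DABCO‑mediated 1,3‑acyloxy shift of MBH esters. HF·pyridine/pyridine in THF at 0 °C then removes both silyl groups and the route comes back at 17.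

**Step 10.** Risk: the conjugated heptaenal is a poor MBH electrophile and 14 may dimerise (Rauhut–Currier) first. The fallback sets out from 14 and 9 and replaces amine catalysis by the known stoichiometric thia‑Michael/aldol tandem: Me2AlSPh (one extra equivalent per free OH, CH2Cl2/THF, −78 °C) adds to 14 to give the β‑phenylthio aluminium enolate regiospecifically, and 9 is then added to give the β‑hydroxy α‑(phenylthiomethyl) ketone F5. Oxidation at sulfur (NaIO4, aq. MeOH, 0 °C) gives the sulfoxide F6, and thermal sulfoxide elimination (PhMe, CaCO3, 60–70 °C) brings the route back at 15.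

**Step 8.** Risk: the tetrasubstituted, neopentyl‑flanked vinyl iodide may not couple with the zinc amide enolate. The fallback sets out from 12 and bypasses 13: Stille coupling with (Z)‑tributyl(2‑ethoxyvinyl)stannane (Pd2(dba)3, AsPh3, CuI, NMP, 60 °C) gives the dienol ether F7, mild hydrolysis (aq. oxalic acid, THF) gives the β,γ‑unsaturated aldehyde F8, and vinylmagnesium bromide gives the allylic alcohol F9. MnO2 (CH2Cl2, rt) oxidises only the allylic carbinol and the route comes back at 14.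

## Further compounds

F1 | step 11 | (2E,4E,6E,8E,10E,12E,14E)‑15‑[(1R,4R)‑4‑[(tert‑butyldimethylsilyl)oxy]‑2,6,6‑trimethylcyclohex‑2‑en‑1‑yl]‑4,9,13‑trimethylpentadeca‑2,4,6,8,10,12,14‑heptaenal | O=C/C=C/C(C)=C/C=C/C=C(C)/C=C/C=C(C)/C=C/[C@H]1C(C)=C[C@H](O[Si](C)(C)C(C)(C)C)CC1(C)C
F2 | step 11 | 1‑[(4R)‑4‑[(tert‑butyldimethylsilyl)oxy]‑2,6,6‑trimethylcyclohex‑1‑en‑1‑yl]but‑3‑en‑2‑one | C=CC(=O)CC1=C(C)C[C@@H](O[Si](C)(C)C(C)(C)C)CC1(C)C
F3 | step 11 | 3,3′‑bis‑O‑TBS ether of MBH carbinol 15 | C=C(C(O)/C=C/C(C)=C/C=C/C=C(C)/C=C/C=C(C)/C=C/[C@H]1C(C)=C[C@H](O[Si](C)(C)C(C)(C)C)CC1(C)C)C(=O)CC1=C(C)C[C@@H](O[Si](C)(C)C(C)(C)C)CC1(C)C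
F4 | step 11 | 3,3′‑bis‑O‑TBS ether of siphonein 17 | CCCCCCCCC/C=C/C(=O)OC\C(=C/C=C/C(C)=C/C=C/C=C(C)/C=C/C=C(C)/C=C/[C@H]1C(C)=C[C@H](O[Si](C)(C)C(C)(C)C)CC1(C)C)C(=O)CC1=C(C)C[C@@H](O[Si](C)(C)C(C)(C)C)CC1(C)C
F5 | step 10 | (5E,7E,9E,11E,13E,15E,17E)‑4‑hydroxy‑1‑[(4R)‑4‑hydroxy‑2,6,6‑trimethylcyclohex‑1‑en‑1‑yl]‑18‑[(1R,4R)‑4‑hydroxy‑2,6,6‑trimethylcyclohex‑2‑en‑1‑yl]‑7,12,16‑trimethyl‑3‑[(phenylsulfanyl)methyl]octadeca‑5,7,9,11,13,15,17‑heptaen‑2‑one | O=C(CC1=C(C)C[C@@H](O)CC1(C)C)C(CSc1ccccc1)C(O)/C=C/C(C)=C/C=C/C=C(C)/C=C/C=C(C)/C=C/[C@H]1C(C)=C[C@H](O)CC1(C)C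
F6 | step 10 | the corresponding 3‑[(phenylsulfinyl)methyl] ketone (sulfoxide of F5) | O=C(CC1=C(C)C[C@@H](O)CC1(C)C)C(CS(=O)c1ccccc1)C(O)/C=C/C(C)=C/C=C/C=C(C)/C=C/C=C(C)/C=C/[C@H]1C(C)=C[C@H](O)CC1(C)C
F7 | step 8 | (1R)‑4‑[(Z)‑2‑ethoxyethenyl]‑3,5,5‑trimethylcyclohex‑3‑en‑1‑ol | CCO/C=C\C1=C(C)C[C@@H](O)CC1(C)C
F8 | step 8 | [(4R)‑4‑hydroxy‑2,6,6‑trimethylcyclohex‑1‑en‑1‑yl]acetaldehyde | O=CCC1=C(C)C[C@@H](O)CC1(C)C
F9 | step 8 | 1‑[(4R)‑4‑hydroxy‑2,6,6‑trimethylcyclohex‑1‑en‑1‑yl]but‑3‑en‑2‑ol (both carbinol epimers) | C=CC(O)CC1=C(C)C[C@@H](O)CC1(C)C
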